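**Retrosynthetic overview**

- Feature: the C1–C2–C3 chain is a reduced chalcone. Ring A (2-methoxy-4-hydroxyphenyl) sits on the C1 carbinol, ring B (4-hydroxy-3-prenylphenyl) on the C3 methylene, and C2 carries the esterified oxygen, so C1 is a former enone carbonyl and the C2 oxygen can be introduced on the enone.
- Late disconnections: C2–O acyl bond (silyl-protected syringoyl chloride), then C3–H back to the benzylic C3–O bond of a trans oxirane, then C1–H back to the epoxy ketone.
- Key disconnection: oxirane C2–O and C3–O bonds back to the (E)-chalcone by asymmetric nucleophilic epoxidation.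
- Early disconnections: enone C2=C3 back to the ring A acetophenone and the ring B aldehyde (aprotic aldol, then dehydration); ring B aldehyde back to 4-hydroxybenzaldehyde and prenyl bromide.
- Rings: the three benzene rings are bought; the only ring made is the oxirane (step 6), which is opened again at C3 in step 9.

Key step: step 6

Remark: the target SMILES is read as (1S,2R), the anti (erythro) arrangement of O1 and O2; Zn(BH4)2 is taken as a pre-formed ethereal solution.

**Route**

Step 1
Reactants: 1 1-(4-hydroxy-2-methoxyphenyl)ethanone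
Product: 2 1-[2-methoxy-4-(triisopropylsilyloxy)phenyl]ethanone
Conditions: TIPSCl, imidazole, DMF, rt
Reagents that add atoms: triisopropylsilyl chloride, CC(C)[Si](Cl)(C(C)C)C(C)C
Why: Imidazole-promoted O-silylation of the phenol, the bulky triisopropylsilyl ether being chosen to survive amide base, amine base, hydroperoxide and hydride later.

Step 2
Reactants: 3 4-hydroxybenzaldehyde; 4 prenyl bromide
Product: 5 4-hydroxy-3-(3-methylbut-2-en-1-yl)benzaldehyde
Conditions: KOH, H2O, rt
Reagents that add atoms: none
Why: Ortho C-alkylation of an ambident phenoxide, in which water hydrogen-bonds the phenoxide oxygen so that the allylic bromide is attacked by the ring carbon ortho to oxygen (para is blocked by CHO), the O-prenyl ether and the diprenylated phenol being the expected by-products removed by chromatography.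

Step 3
Reactants: 5 4-hydroxy-3-(3-methylbut-2-en-1-yl)benzaldehyde
Product: 6 3-(3-methylbut-2-en-1-yl)-4-(triisopropylsilyloxy)benzaldehyde
Conditions: TIPSCl, imidazole, DMF, rt
Reagents that add atoms: triisopropylsilyl chloride, CC(C)[Si](Cl)(C(C)C)C(C)C
Why: Imidazole-promoted O-silylation of the phenol, which masks the acidic OH before enolate chemistry and removes the phenoxide that would deactivate the later enone.

Step 4
Reactants: 2 1-[2-methoxy-4-(triisopropylsilyloxy)phenyl]ethanone; 6 3-(3-methylbut-2-en-1-yl)-4-(triisopropylsilyloxy)benzaldehyde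
Product: 8 rac-3-hydroxy-1-[2-methoxy-4-(triisopropylsilyloxy)phenyl]-3-[3-(3-methylbut-2-en-1-yl)-4-(triisopropylsilyloxy)phenyl]propan-1-one, via lithium enolate 7 (not isolated)
Conditions: LiN(SiMe3)2, THF, −78 °C; then 6, −78 °C; AcOH quench
Reagents that add atoms: none
Why: Directed crossed aldol addition of the kinetic lithium enolate of the methyl ketone to the non-enolisable aldehyde under aprotic conditions, which spare the base-labile aryl silyl ethers that an alcoholic-hydroxide Claisen–Schmidt condensation would cleave; the new carbinol centre is racemic and is removed in step 5.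

Step 5
Reactants: 8 rac-β-hydroxy ketone
Product: 10 (E)-1-[2-methoxy-4-(triisopropylsilyloxy)phenyl]-3-[3-(3-methylbut-2-en-1-yl)-4-(triisopropylsilyloxy)phenyl]prop-2-en-1-one, via β-mesyloxy ketone 9 (not isolated)
Conditions: MsCl, Et3N (excess), CH2Cl2, 0 °C → rt
Reagents that add atoms: none
Why: Mesylation followed by E1cB elimination of the β-mesyloxy ketone gives the conjugated enone, the (E) geometry being the thermodynamically favoured one with aryl and aroyl trans.

Step 6
Reactants: 10 (E)-chalcone
Product: 11 [2-methoxy-4-(triisopropylsilyloxy)phenyl]{(2R,3S)-3-[3-(3-methylbut-2-en-1-yl)-4-(triisopropylsilyloxy)phenyl]oxiran-2-yl}methanone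
Conditions: poly-L-leucine (immobilised, pre-activated), urea–H2O2, DBU, THF, rt
Reagents that add atoms: urea–hydrogen peroxide adduct, NC(N)=O.OO
Why: Juliá–Colonna epoxidation, the polypeptide-catalysed form of the Weitz–Scheffer reaction that is well precedented for chalcones: hydroperoxide anion (from urea–H2O2 and DBU), held together with the enone carbonyl by the N-terminal amide NH groups of the α-helical poly-L-leucine, adds to C3 of the enone. The β-peroxy enolate then closes the oxirane by attack of C2 on the proximal peroxide oxygen with loss of hydroxide, a 3-exo-tet closure that forms the C2–O bond after the C3–O bond. Both new stereocentres follow from the enone face that the helix exposes to the oxidant (catalyst control, poly-L-leucine giving the (2R,3S) series as for chalcone itself), and the trans relation follows from the (E)-enone through closure in the less hindered arrangement. The step needs chemoselectivity for the enone over the prenyl alkene, which is secured because the oxidant is a nucleophile and the trisubstituted alkene is electron-rich. It also needs the aryl O–Si bonds to survive hydroperoxide and DBU, for which the bulky triisopropylsilyl groups and the water-free medium were chosen. Because both rings carry donor groups the enone is a weak acceptor, so long reaction times with re-charging of oxidant and catalyst are expected.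

Step 7
Reactants: 11 (2R,3S)-epoxy ketone
Product: 12 (S)-[2-methoxy-4-(triisopropylsilyloxy)phenyl]{(2S,3S)-3-[3-(3-methylbut-2-en-1-yl)-4-(triisopropylsilyloxy)phenyl]oxiran-2-yl}methanol (anti epoxy alcohol)
Conditions: Zn(BH4)2, Et2O, −20 → 0 °C; H2O quench
Reagents that add atoms: none
Why: Chelation-controlled borohydride reduction of an α,β-epoxy ketone, in which zinc bridges the carbonyl and oxirane oxygens in the s-cis arrangement and hydride enters from the face away from C3, giving the anti (erythro) epoxy alcohol and so setting C1 as (S) under substrate control by C2.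

Step 8
Reactants: 12 anti epoxy alcohol
Product: 13 (2R,3S)-2-{(S)-[2-methoxy-4-(triisopropylsilyloxy)phenyl](triethylsilyloxy)methyl}-3-[3-(3-methylbut-2-en-1-yl)-4-(triisopropylsilyloxy)phenyl]oxirane
Conditions: TESCl, imidazole, DMAP (cat.), CH2Cl2, 0 °C → rt
Reagents that add atoms: triethylsilyl chloride, CC[Si](Cl)(CC)CC
Why: Silylation of the secondary alcohol with a silyl chloride and imidazole, which unlike a silyl triflate is not Lewis acidic enough to open the electron-rich aryl oxirane; the triethylsilyl group blocks alkoxide-directed hydride delivery to C2 in step 9 and comes off easily at the end (the C2 descriptor changes from S to R only through CIP priorities).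

Step 9
Reactants: 13 silylated epoxy alcohol
Product: 14 (1S,2R)-1-[2-methoxy-4-(triisopropylsilyloxy)phenyl]-3-[3-(3-methylbut-2-en-1-yl)-4-(triisopropylsilyloxy)phenyl]-1-(triethylsilyloxy)propan-2-ol
Conditions: LiAlH4, THF, 0 °C; Na2SO4·10H2O quench
Reagents that add atoms: none
Why: Regioselective SN2 hydride opening of an aryl oxirane at the benzylic carbon C3, which is activated by ring B while C2 is shielded by the branched silyloxy-bearing C1, so the C2–O bond and its configuration are untouched and C3 becomes the methylene group.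

Step 10
Reactants: 15 syringic acid
Product: 17 4-(tert-butyldimethylsilyloxy)-3,5-dimethoxybenzoic acid, via bis-silyl syringate 16 (not isolated)
Conditions: TBSCl (2.5 equiv.), imidazole, DMF, rt; then AcOH, THF/H2O, rt
Reagents that add atoms: tert-butyldimethylsilyl chloride, CC(C)(C)[Si](C)(C)Cl
Why: Exhaustive silylation followed by selective hydrolysis of the labile silyl ester in aqueous acetic acid, to which the hindered aryl silyl ether is stable.

Step 11
Reactants: 17 4-(tert-butyldimethylsilyloxy)-3,5-dimethoxybenzoic acid
Product: 18 4-(tert-butyldimethylsilyloxy)-3,5-dimethoxybenzoyl chloride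
Conditions: (COCl)2, DMF (cat.), CH2Cl2, 0 °C → rt; concentrate, use crude
Reagents that add atoms: oxalyl chloride, O=C(Cl)C(=O)Cl
Why: DMF-catalysed (Vilsmeier-type) conversion of the carboxylic acid into the acid chloride with loss of CO, CO2 and HCl.

Step 12
Reactants: 14 (1S,2R)-alcohol; 18 acid chloride
Product: 19 (1S,2R)-1-[2-methoxy-4-(triisopropylsilyloxy)phenyl]-3-[3-(3-methylbut-2-en-1-yl)-4-(triisopropylsilyloxy)phenyl]-1-(triethylsilyloxy)propan-2-yl 4-(tert-butyldimethylsilyloxy)-3,5-dimethoxybenzoate
Conditions: DMAP, Et3N, CH2Cl2, 0 °C → rt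
Reagents that add atoms: none
Why: DMAP-catalysed acylation through the N-acylpyridinium ion of the only free hydroxyl, C2–OH, with no bond to a stereocentre broken so that C2 stays (R).

Step 13
Reactants: 19 fully silylated ester
Product: 20 Eryvarinol B, (1S,2R)-1-hydroxy-1-(4-hydroxy-2-methoxyphenyl)-3-[4-hydroxy-3-(3-methylbut-2-en-1-yl)phenyl]propan-2-yl 4-hydroxy-3,5-dimethoxybenzoate
Conditions: Bu4NF, AcOH (1:1), THF, 0 °C → rt
Reagents that add atoms: none
Why: Fluoride-driven cleavage of all four Si–O bonds (three aryl silyl ethers and the C1 triethylsilyl ether), buffered with acetic acid so that no alkoxide or phenoxide builds up, which suppresses 1,2-migration of the aroyl group from O2 to O1 and quinone-methide formation from the para-hydroxybenzylic alcohol and leaves the ester and prenyl group intact.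

**Compound list**

1 | 1-(4-hydroxy-2-methoxyphenyl)ethanone | COc1cc(O)ccc1C(C)=O | starting material
2 | 1-[2-methoxy-4-(triisopropylsilyloxy)phenyl]ethanone | COc1cc(O[Si](C(C)C)(C(C)C)C(C)C)ccc1C(C)=O | intermediate
3 | 4-hydroxybenzaldehyde | O=Cc1ccc(O)cc1 | starting material
4 | prenyl bromide (1-bromo-3-methylbut-2-ene) | CC(C)=CCBr | starting material
5 | 4-hydroxy-3-(3-methylbut-2-en-1-yl)benzaldehyde | O=Cc1ccc(O)c(CC=C(C)C)c1 | intermediate
6 | 3-(3-methylbut-2-en-1-yl)-4-(triisopropylsilyloxy)benzaldehyde | O=Cc1ccc(O[Si](C(C)C)(C(C)C)C(C)C)c(CC=C(C)C)c1 | intermediate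
7 | lithium enolate of 2 | COc1cc(O[Si](C(C)C)(C(C)C)C(C)C)ccc1C(=C)[O-].[Li+] | intermediate
8 | rac-3-hydroxy-1-[2-methoxy-4-(triisopropylsilyloxy)phenyl]-3-[3-(3-methylbut-2-en-1-yl)-4-(triisopropylsilyloxy)phenyl]propan-1-one | COc1cc(O[Si](C(C)C)(C(C)C)C(C)C)ccc1C(=O)CC(O)c1ccc(O[Si](C(C)C)(C(C)C)C(C)C)c(CC=C(C)C)c1 | intermediate
9 | 3-methanesulfonate of 8 (β-mesyloxy ketone) | COc1cc(O[Si](C(C)C)(C(C)C)C(C)C)ccc1C(=O)CC(OS(C)(=O)=O)c1ccc(O[Si](C(C)C)(C(C)C)C(C)C)c(CC=C(C)C)c1 | intermediate
10 | (E)-1-[2-methoxy-4-(triisopropylsilyloxy)phenyl]-3-[3-(3-methylbut-2-en-1-yl)-4-(triisopropylsilyloxy)phenyl]prop-2-en-1-one | COc1cc(O[Si](C(C)C)(C(C)C)C(C)C)ccc1C(=O)/C=C/c1ccc(O[Si](C(C)C)(C(C)C)C(C)C)c(CC=C(C)C)c1 | intermediate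
11 | (2R,3S)-epoxy ketone | COc1cc(O[Si](C(C)C)(C(C)C)C(C)C)ccc1C(=O)[C@@H]1O[C@H]1c1ccc(O[Si](C(C)C)(C(C)C)C(C)C)c(CC=C(C)C)c1 | intermediate
12 | (1S,2S,3S) anti epoxy alcohol | COc1cc(O[Si](C(C)C)(C(C)C)C(C)C)ccc1[C@H](O)[C@@H]1O[C@H]1c1ccc(O[Si](C(C)C)(C(C)C)C(C)C)c(CC=C(C)C)c1 | intermediate
13 | C1 triethylsilyl ether of 12 | COc1cc(O[Si](C(C)C)(C(C)C)C(C)C)ccc1[C@H](O[Si](CC)(CC)CC)[C@@H]1O[C@H]1c1ccc(O[Si](C(C)C)(C(C)C)C(C)C)c(CC=C(C)C)c1 | intermediate
14 | (1S,2R)-1-[2-methoxy-4-(triisopropylsilyloxy)phenyl]-3-[3-(3-methylbut-2-en-1-yl)-4-(triisopropylsilyloxy)phenyl]-1-(triethylsilyloxy)propan-2-ol | COc1cc(O[Si](C(C)C)(C(C)C)C(C)C)ccc1[C@H](O[Si](CC)(CC)CC)[C@@H](Cc1ccc(O[Si](C(C)C)(C(C)C)C(C)C)c(CC=C(C)C)c1)O | intermediate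
15 | syringic acid | COc1cc(C(=O)O)cc(OC)c1O | starting material
16 | tert-butyldimethylsilyl 4-(tert-butyldimethylsilyloxy)-3,5-dimethoxybenzoate | COc1cc(C(=O)O[Si](C)(C)C(C)(C)C)cc(OC)c1O[Si](C)(C)C(C)(C)C | intermediate
17 | 4-(tert-butyldimethylsilyloxy)-3,5-dimethoxybenzoic acid | COc1cc(C(=O)O)cc(OC)c1O[Si](C)(C)C(C)(C)C | intermediate
18 | 4-(tert-butyldimethylsilyloxy)-3,5-dimethoxybenzoyl chloride | COc1cc(C(=O)Cl)cc(OC)c1O[Si](C)(C)C(C)(C)C | intermediate
19 | (1S,2R) fully silylated ester | COc1cc(O[Si](C(C)C)(C(C)C)C(C)C)ccc1[C@H](O[Si](CC)(CC)CC)[C@@H](Cc1ccc(O[Si](C(C)C)(C(C)C)C(C)C)c(CC=C(C)C)c1)OC(=O)c1cc(OC)c(O[Si](C)(C)C(C)(C)C)c(OC)c1 | intermediate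
20 | Eryvarinol B | COc1cc(O)ccc1[C@H](O)[C@@H](Cc1ccc(O)c(CC=C(C)C)c1)OC(=O)c1cc(OC)c(O)c(OC)c1 | target

**Step count and risks**

Total: 13 steps. Longest linear sequence: 10 steps (3 → 5 → 6 → 8 → 10 → 11 → 12 → 13 → 14 → 19 → 20; steps 2, 3, 4, 5, 6, 7, 8, 9, 12, 13).

Steps most likely to fail:

Step 6. The doubly donor-substituted enone may accept hydroperoxide only slowly. Uncatalysed background epoxidation would then erode the enantioface selectivity, and prolonged contact with hydroperoxide and DBU could cleave the aryl silyl ethers, above all the one para to the carbonyl. The fallback sets out from 10 and moves the stereodefining event to a hydroxyl-directed epoxidation. 1,2-Reduction of the enone with i-Bu2AlH (toluene, −78 °C) should give the racemic (E)-allylic alcohol F1. Kinetic-resolution Sharpless epoxidation of it (Ti(OiPr)4, L-(+)-diisopropyl tartrate, about 0.6 equiv. tert-butyl hydroperoxide, 4 Å molecular sieves, CH2Cl2, −20 °C) is expected to epoxidise the fast-reacting (R)-enantiomer on the face that gives the erythro (1S,2S,3S) epoxy alcohol, so the route is rejoined at 12. The slow (S)-enantiomer of F1 can be oxidised back to 10 with MnO2 and recycled. The prenyl alkene carries no directing hydroxyl and should be left alone, and no strong base meets the silyl ethers.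

Step 9. Hydride may attack C2 instead of C3, which would give the 1,3-dioxygenated isomer, and the aluminate formed at O2 may take over the triethylsilyl group from O1 by a 1,2-silyl shift. The fallback sets out from 13 and opens the oxirane by a radical instead of a polar path. Titanocene monochloride Cp2TiCl (trivalent titanium, made from Cp2TiCl2 and Zn dust in THF) with excess 1,4-cyclohexadiene should cleave the C3–O bond homolytically to the benzylic radical, whose regiochemistry is set by radical stability and not by steric access. Hydrogen-atom transfer and mild aqueous work-up of the titanium alkoxide at O2 then return the route at 14. No new compound is made on the way.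

Step 13. The hindered C1 silyl ether may cleave only slowly, and during that time the freed phenoxides and the C1 oxygen sit under fluoride. The aroyl group may then migrate from O2 to O1, or the para-hydroxybenzylic C1–OH may be lost through a quinone methide. The fallback sets out from 19 and unmasks in two stages instead of one. HF·pyridine buffered with pyridine (THF, 0 °C) should remove only the alkyl triethylsilyl ether and give the C1-hydroxy tris(aryl silyl ether) ester F2, in which ring A is still silylated and cannot form a quinone methide. The three aryl silyl ethers, which cleave within minutes, are then removed with Bu4NF/AcOH in THF at −20 °C, so the free C1–OH and C2 ester pair meets fluoride only briefly, and the route comes back at 20.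

**Further compounds**

F1 | step 6 | rac-(E)-1-[2-methoxy-4-(triisopropylsilyloxy)phenyl]-3-[3-(3-methylbut-2-en-1-yl)-4-(triisopropylsilyloxy)phenyl]prop-2-en-1-ol | COc1cc(O[Si](C(C)C)(C(C)C)C(C)C)ccc1C(O)/C=C/c1ccc(O[Si](C(C)C)(C(C)C)C(C)C)c(CC=C(C)C)c1
F0 | step 9 | none | none
F2 | step 13 | (1S,2R)-1-hydroxy-1-[2-methoxy-4-(triisopropylsilyloxy)phenyl]-3-[3-(3-methylbut-2-en-1-yl)-4-(triisopropylsilyloxy)phenyl]propan-2-yl 4-(tert-butyldimethylsilyloxy)-3,5-dimethoxybenzoate | COc1cc(O[Si](C(C)C)(C(C)C)C(C)C)ccc1[C@H](O)[C@@H](Cc1ccc(O[Si](C(C)C)(C(C)C)C(C)C)c(CC=C(C)C)c1)OC(=O)c1cc(OC)c(O[Si](C)(C)C(C)(C)C)c(OC)c1
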